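Retrosynthesis: the C8 methyl ether is cut first; ring A is then cut at C8–C8a and C4a–C5 into dimethyl squarate and a 2-aryl-4-pyranone metallated at the future C4a; the pyranone is cut at O1–C8a and C2–C3 into 3,4,5-trimethoxybenzoyl chloride and an α-iodinated 4-methoxybutenone.
Forward: ring B is bought; ring C (the 4-pyranone) is closed second, with the iodine already in place; ring A is made last by squarate addition and thermal ring expansion; the C8 hydroxyl is methylated at the end.
Enabling feature: C5, C6, C7 and C8 of ring A (O, OMe, OMe, O) are the four carbons of dimethyl squarate. The C4a–C8a bond is the enol-ether double bond of the pyranone, whose CH next to the ring oxygen (future C8a) can accept the ketene carbon. The C5 hydroxyl is hydrogen-bonded to the C4 carbonyl, which sets it apart from the C8 hydroxyl.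
Stereochemistry: the target has none; the single carbinol stereocentre made on the way is racemic and becomes aromatic C5, and the enone geometry disappears when ring C closes.
Key step: step 5

Assumption: atom labels C2 to C8a are those of the chromen-4-one skeleton of the target; the iodo enone is drawn as the Z isomer by analogy with bromination of the same enone, and its geometry is lost when ring C closes; the tetramethoxylated hydroxyacetophenone used in one fallback is taken as purchasable.

Step 1
Reactants: 1 (E)-4-methoxybut-3-en-2-one
Product: 3 (Z)-3-iodo-4-methoxybut-3-en-2-one, via ICl adduct 2 (not isolated)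
Conditions: ICl, CH2Cl2, −78 °C; then Et3N, −78 to 0 °C
Reagents that add atoms: iodine monochloride, ClI
Why: ICl should deliver iodine to the nucleophilic α-carbon of the push-pull enol ether while chloride caps the oxocarbenium ion, and Et3N then removes the acidic α-hydrogen with loss of chloride (addition–elimination α-halogenation of a vinylogous ester, the same sequence as the standard bromination of this enone), so the halogen sits on the future C4a before any ring exists.

Step 2
Reactants: 3 (Z)-3-iodo-4-methoxybut-3-en-2-one (2 equiv); 4 3,4,5-trimethoxybenzoyl chloride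
Product: 6 (4Z)-4-iodo-5-methoxy-1-(3,4,5-trimethoxyphenyl)pent-4-ene-1,3-dione, via lithium enolate 5 (not isolated)
Conditions: LiN(SiMe3)2 (2 equiv), THF, −78 °C; then 4 (1 equiv), −78 °C; aq NH4Cl; crude product carried on
Reagents that add atoms: none
Why: LiN(SiMe3)2 at −78 °C should remove a methyl hydrogen of 3 kinetically, and the cross-conjugated lithium enolate is then C-acylated by the acid chloride in a Claisen-type condensation, the second equivalent of enolate taking up the acidic proton of the 1,3-diketone so that the product is protected from further acylation.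

Step 3
Reactants: 6 (4Z)-4-iodo-5-methoxy-1-(3,4,5-trimethoxyphenyl)pent-4-ene-1,3-dione
Product: 7 5-iodo-2-(3,4,5-trimethoxyphenyl)-4H-pyran-4-one
Conditions: TFA, CH2Cl2, rt
Reagents that add atoms: none
Why: Acid should promote 6-endo conjugate addition of the enol oxygen of the aryl ketone to the methoxyvinyl carbon followed by loss of methanol, the standard addition–elimination closure of 4-pyranones from 5-methoxypent-4-ene-1,3-diones, which forms the O1–C8a bond and erases the alkene geometry.

Step 4
Reactants: 7 5-iodo-2-(3,4,5-trimethoxyphenyl)-4H-pyran-4-one; 8 dimethyl squarate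
Product: 10 4-hydroxy-2,3-dimethoxy-4-[4-oxo-6-(3,4,5-trimethoxyphenyl)-4H-pyran-3-yl]cyclobut-2-en-1-one (racemic), via pyranonylmagnesium chloride 9 (not isolated)
Conditions: iPrMgCl·LiCl (1.1 equiv), THF, −78 to −40 °C; then cannulated into 8 (1.2 equiv), THF, −78 °C; aq NH4Cl, −78 °C
Reagents that add atoms: none
Why: The C–I bond of the α-iodo enone unit should undergo iodine–magnesium exchange with iPrMgCl·LiCl at low temperature faster than the reagent adds to the ring, by analogy with the exchange on 3-iodochromones, and the sp2 organomagnesium then adds 1,2 to one of the two equivalent squarate carbonyl groups (the standard entry to 4-substituted 4-hydroxycyclobutenones); the carbinol stereocentre forms racemic and is erased in step 5.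

Step 5
Reactants: 10 4-hydroxy-2,3-dimethoxy-4-[4-oxo-6-(3,4,5-trimethoxyphenyl)-4H-pyran-3-yl]cyclobut-2-en-1-one (racemic)
Product: 13 5,8-dihydroxy-6,7-dimethoxy-2-(3,4,5-trimethoxyphenyl)-4H-chromen-4-one, via dienylketene 11 (not isolated), via cyclohexadienone 12 (not isolated)
Conditions: toluene (degassed, about 0.01 M), 110 °C, Ar; aq Na2S2O4 wash if any quinone has formed
Reagents that add atoms: none
Why: Proposed new method: heating 10 should open the cyclobutenone by 4π conrotatory cleavage of its C1–C4 bond with the hydroxyl turning outward, giving dienylketene 11 with the pyranone on the same side as the ketene; 11 then undergoes thermal 6π electrocyclisation between the ketene carbon and the pyranone CH next to the ring oxygen, and cyclohexadienone 12 enolises by loss of the ring-fusion hydrogen to hydroquinone 13. The closest known reaction type is the Moore rearrangement of 4-alkenyl-, 4-aryl- and 4-heteroaryl-4-hydroxycyclobutenones made from squarate esters, which has not been shown with a 4-oxo-4H-pyran-3-yl group as the unsaturated partner. Ring A is the only ring closed, by 6π electrocyclisation that forms the C8–C8a bond, the C4a–C5 bond having been made in step 4. No stereocentre survives, since the carbinol carbon of 10 becomes aromatic C5 and the sp3 ring-fusion carbon of 12 is flattened on tautomerisation. The step needs the right torquoselectivity and a single site of closure: the first is secured by the donor hydroxyl on the breaking bond, which prefers outward rotation; the second by the point of attachment, whose only ring neighbours are the carbonyl carbon and the hydrogen-bearing carbon of a weakly aromatic enol-ether double bond. Dilute, degassed conditions should hold back ketene oligomerisation and oxidation to the 5,8-quinone.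

Step 6
Reactants: 13 5,8-dihydroxy-6,7-dimethoxy-2-(3,4,5-trimethoxyphenyl)-4H-chromen-4-one
Product: 14 Gardenin A
Conditions: Me2SO4 (1.05 equiv), K2CO3, acetone (degassed), reflux, Ar
Reagents that add atoms: dimethyl sulfate, COS(=O)(=O)OC
Why: Williamson O-methylation under mild base should reach only the free C8 phenol, because the C5 hydroxyl is held in a six-membered hydrogen bond to the C4 carbonyl and is far less acidic and nucleophilic (the classical basis for partial methylation of 5-hydroxyflavones), while one equivalent of reagent and exclusion of air guard against over-methylation and quinone formation.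

Compound list
1 | (E)-4-methoxybut-3-en-2-one | CO/C=C/C(C)=O | starting material
2 | 4-chloro-3-iodo-4-methoxybutan-2-one (ICl adduct, mixture of diastereomers) | COC(Cl)C(I)C(C)=O | intermediate (not isolated)
3 | (Z)-3-iodo-4-methoxybut-3-en-2-one | CO/C=C(\I)C(C)=O | intermediate
4 | 3,4,5-trimethoxybenzoyl chloride | COc1cc(C(Cl)=O)cc(OC)c1OC | starting material
5 | lithium (3Z)-3-iodo-4-methoxybuta-1,3-dien-2-olate (lithium enolate of 3) | C=C(O[Li])/C(I)=C/OC | intermediate (not isolated)
6 | (4Z)-4-iodo-5-methoxy-1-(3,4,5-trimethoxyphenyl)pent-4-ene-1,3-dione | COc1cc(C(=O)CC(=O)/C(I)=C/OC)cc(OC)c1OC | intermediate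
7 | 5-iodo-2-(3,4,5-trimethoxyphenyl)-4H-pyran-4-one | COc1cc(-c2cc(=O)c(I)co2)cc(OC)c1OC | intermediate
8 | dimethyl squarate (3,4-dimethoxycyclobut-3-ene-1,2-dione) | COC1=C(OC)C(=O)C1=O | starting material
9 | [4-oxo-6-(3,4,5-trimethoxyphenyl)-4H-pyran-3-yl]magnesium chloride (LiCl complex) | COc1cc(-c2cc(=O)c([Mg]Cl)co2)cc(OC)c1OC | intermediate (not isolated)
10 | 4-hydroxy-2,3-dimethoxy-4-[4-oxo-6-(3,4,5-trimethoxyphenyl)-4H-pyran-3-yl]cyclobut-2-en-1-one (racemic) | COC1=C(OC)C(O)(c2coc(-c3cc(OC)c(OC)c(OC)c3)cc2=O)C1=O | intermediate
11 | (3Z)-4-hydroxy-2,3-dimethoxy-4-[4-oxo-6-(3,4,5-trimethoxyphenyl)-4H-pyran-3-yl]buta-1,3-dien-1-one (dienylketene, pyranone cis to the ketene) | O=C=C(OC)/C(OC)=C(/O)c1coc(-c2cc(OC)c(OC)c(OC)c2)cc1=O | intermediate (not isolated)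
12 | 5-hydroxy-6,7-dimethoxy-2-(3,4,5-trimethoxyphenyl)-8aH-chromene-4,8-dione (racemic at C8a) | COc1cc(C2=CC(=O)C3=C(O)C(OC)=C(OC)C(=O)C3O2)cc(OC)c1OC | intermediate (not isolated)
13 | 5,8-dihydroxy-6,7-dimethoxy-2-(3,4,5-trimethoxyphenyl)-4H-chromen-4-one | COc1cc(-c2cc(=O)c3c(O)c(OC)c(OC)c(O)c3o2)cc(OC)c1OC | intermediate
14 | Gardenin A, 5-hydroxy-6,7,8-trimethoxy-2-(3,4,5-trimethoxyphenyl)-4H-chromen-4-one | COc1cc(-c2cc(=O)c3c(O)c(OC)c(OC)c(OC)c3o2)cc(OC)c1OC | target

Total step count: 6
Longest linear sequence: 6 steps (1 to 3 to 6 to 7 to 10 to 13 to 14); 4 and 8 are bought and enter at steps 2 and 4.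

The three steps most likely to fail, riskiest first:

The first risk lies in step 5, the one step put forward as a new method. The ketene may be consumed before it closes onto the pyranone: the hydroxyl may rotate inward and lactonise to a butenolide, closure onto the electron-poor, weakly aromatic enol-ether bond may be slow enough for oligomerisation to win, or the hydroquinone may autoxidise during isolation. The fallback uses known flavone chemistry, sets out from 4 and comes back to the route at 14. The ring A ketone 1-(2-hydroxy-3,4,5,6-tetramethoxyphenyl)ethan-1-one F1 would be converted into its dianion with LiN(SiMe3)2 (3 equiv) in THF at −78 °C and C-aroylated by 4 in a Claisen condensation, which should give 1-(2-hydroxy-3,4,5,6-tetramethoxyphenyl)-3-(3,4,5-trimethoxyphenyl)propane-1,3-dione F2 after acidic work-up. Cyclodehydration with H2SO4 in AcOH at 100 °C would then give 5,6,7,8-tetramethoxy-2-(3,4,5-trimethoxyphenyl)-4H-chromen-4-one F3 with loss of water. BCl3 in CH2Cl2 at 0 °C, chelated between the C4 carbonyl and the peri oxygen, would finally remove only the C5 methyl group and give 14.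

The second risk lies in step 4. The alkyl Grignard reagent may add in conjugate fashion to the pyranone instead of exchanging, the magnesiated pyranone may ring-open by β-elimination of the ring oxygen, or its addition to the squarate may stall or go 1,4 with loss of methoxide. The fallback sets out from 7 and comes back to the route at 10. It makes the carbon–metal bond by oxidative insertion of zinc metal instead of exchange with a basic organomagnesium reagent: zinc dust with LiCl in THF at 25 °C would give iodo[4-oxo-6-(3,4,5-trimethoxyphenyl)-4H-pyran-3-yl]zinc F4 as its LiCl complex. This non-basic organometallic should neither attack the pyranone nor ring-open, and its 1,2-addition to 8 would be driven by MgCl2 as Lewis acid, with NH4Cl quench giving 10.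

The third risk lies in step 2. The amide base may dehydroiodinate the iodo enone (hydrogen and iodine are trans) or attack its β-carbon before enolisation is complete, and the enolate may be acylated on oxygen. The fallback sets out from 1 and comes back to the route at 7; it builds ring C by cycloaddition and brings in the iodine on a ring that offers only one enone α-position. Silylation of 1 (Me3SiCl, Et3N, cat. ZnCl2) would give the diene (E)-1-methoxy-3-(trimethylsilyloxy)buta-1,3-diene F5 for a ZnCl2-promoted hetero-Diels–Alder reaction with purchased 3,4,5-trimethoxybenzaldehyde F6 that, after TFA work-up, should give 2-(3,4,5-trimethoxyphenyl)-2,3-dihydro-4H-pyran-4-one F7 as the racemate. α-Iodination with I2 and pyridine in CH2Cl2 would give 5-iodo-2-(3,4,5-trimethoxyphenyl)-2,3-dihydro-4H-pyran-4-one F8 and dehydrogenation across C2–C3 with DDQ in refluxing dioxane, as for flavanones, would then give 7.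

Further compounds
F1 | step 5 | 1-(2-hydroxy-3,4,5,6-tetramethoxyphenyl)ethan-1-one | CC(=O)c1c(O)c(OC)c(OC)c(OC)c1OC
F2 | step 5 | 1-(2-hydroxy-3,4,5,6-tetramethoxyphenyl)-3-(3,4,5-trimethoxyphenyl)propane-1,3-dione | COc1cc(C(=O)CC(=O)c2c(O)c(OC)c(OC)c(OC)c2OC)cc(OC)c1OC
F3 | step 5 | 5,6,7,8-tetramethoxy-2-(3,4,5-trimethoxyphenyl)-4H-chromen-4-one | COc1cc(-c2cc(=O)c3c(OC)c(OC)c(OC)c(OC)c3o2)cc(OC)c1OC
F4 | step 4 | iodo[4-oxo-6-(3,4,5-trimethoxyphenyl)-4H-pyran-3-yl]zinc | COc1cc(-c2cc(=O)c([Zn]I)co2)cc(OC)c1OC
F5 | step 2 | (E)-1-methoxy-3-(trimethylsilyloxy)buta-1,3-diene | CO/C=C/C(=C)O[Si](C)(C)C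
F6 | step 2 | 3,4,5-trimethoxybenzaldehyde | COc1cc(C=O)cc(OC)c1OC
F7 | step 2 | 2-(3,4,5-trimethoxyphenyl)-2,3-dihydro-4H-pyran-4-one (racemic) | COc1cc(C2CC(=O)C=CO2)cc(OC)c1OC
F8 | step 2 | 5-iodo-2-(3,4,5-trimethoxyphenyl)-2,3-dihydro-4H-pyran-4-one (racemic) | COc1cc(C2CC(=O)C(I)=CO2)cc(OC)c1OC
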